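North-west, charged with 0.48 mM of starting material, had turned 35.2% of it into product by 6.00 min. East, with 31.2 times that charge, still turned 28.3%, so the yield fell far more slowly than the charge grew.

all flasks: free catalyst 3.6 mM
- north-west: starting material 0.48 mM (in portions, 2); partner 27 mM; run made earlier; portions every 4.0 min
- east: starting material 15 mM (in portions, 2); partner 27 mM; run made earlier; portions every 4.0 min
- cedar: starting material 0.60 mM (in portions, 2); partner 27.0 mM; the portions of starting material follow each other after 4.0 min, the first at the start; time 8.0 min
- oak: starting material 2.0 mM (in portions, 2); partner 27.0 mM; the portions of starting material follow each other after 4.0 min, the first at the start; time 8.0 min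
- larch: starting material 6.0 mM (in portions, 2); partner 27.0 mM; the portions of starting material follow each other after 4.0 min, the first at the start; time 8.0 min
- ash: starting material 20 mM (in portions, 2); partner 27.0 mM; the portions of starting material follow each other after 4.0 min, the first at the start; time 8.0 min

| run | time / min | product / % |
|---|---|---|
| north-west | 0.417 | 0.8 |
| north-west | 0.833 | 3.8 |
| north-west | 1.50 | 7.3 |
| north-west | 3.00 | 15.6 |
| north-west | 6.00 | 35.2 |
| east | 1.00 | 3.9 |
| east | 2.50 | 11.3 |
| east | 3.00 | 12.7 |
| east | 5.00 | 22.6 |
| east | 6.00 | 28.3 |

(readings scatter by 0.3 percentage points)

- "hardly changes" means that all values lie within two and a half points (for a concentration: within two and a half percent of the largest)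

* [product] at the end for cedar, oak, larch, ash, in this order
* the course of these numbers from the first flask to the last (falls, then rises / rises, then falls / hardly changes / falls all the way / rises all the way)

I wanted the one concentration against which a charge must be held to tell the order of the rate. The two yields stood in the ratio 1.24. I assumed that, with this partner, this free catalyst and this schedule of portions, the inverse of the yield at a fixed time climbs linearly with the charge. The readings then give G = 59.1 mM, the half-yield charge: the charge at which the yield stands at half its low-charge value. The pair read at 3.00 min gave 63.1 mM, which comes from different readings.

Now the run in slow motion. In the first instants north-west read 0.8% at 0.417 min and 3.8% at 0.833 min, so product grew faster than time, and I took it that something stood before product and had first to fill. In the middle, north-west at 3.00 min had converted 31.2% of its first portion, which gave a first-order constant k = 0.125 min⁻¹. Even for ash, the charge is 0.339 of G, so I expected a rate bent from first order but not flattened. At the end, if one partner goes per product, the partner at 27.0 mM exceeds ash's charge, and starting material is the limiting reagent.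

Two first-order portions with that k gave 37.4% at 6.00 min and 51.2% at 8.0 min. North-west read lower at 6.00 min, so I scaled down by that ratio and reached a low-charge yield of 48.6%. Dividing by one plus charge over G, my row was 0.289 mM, 0.940 mM, 2.65 mM and 7.26 mM.

The forecast differs from my row: 0.27 mM, 0.89 mM, 2.5 mM and 7.2 mM, lower for cedar and slightly lower for ash. Its course is the same, rises all the way: “The fractional yield falls, but [product] rises throughout.”

The flasks gave 0.290 mM, 0.944 mM, 2.65 mM and 7.11 mM: rises all the way.

    starting material + free catalyst ⇌ catalyst intermediate A (K = 32.0 L mol⁻¹, k = 8.10 L mol⁻¹ s⁻¹)
    catalyst intermediate B → catalyst intermediate C (k = 0.0360 s⁻¹)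
    partner + catalyst intermediate A → catalyst intermediate B (k = 1.50 L mol⁻¹ s⁻¹)
    catalyst intermediate D → free catalyst + product (k = 0.500 s⁻¹)
    catalyst intermediate C → released group + catalyst intermediate D (k = 0.390 s⁻¹)
    starting material ⇌ dormant form (K = 1.10, k = 0.00620 s⁻¹)

In cedar, starting material passed into the dormant form, and at 8.00 min there stood 19.9% starting material, 27.1% dormant form and 48.3% product, with free catalyst at 99.2%. In ash at 8.00 min, catalyst intermediate A held 11.9% and catalyst intermediate B 10.2% of the catalyst, free catalyst stood at 76.2%, and product stood at 35.5% of the charge, beside 36.3% for the low-charge yield over one plus charge over G. For larch the same reckoning gives 44.1%, and its product stood at 44.2% of the charge.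

The numbers in the tables are calculated from invented constants.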